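Ring C is disconnected at O1–C2 and C4–C4a, so that C2, C3, C4 and ring B arrive together as a caffeoyl ester on the ring A phenol oxygen that becomes O1. In one telescoped operation a photo-Fries shift moves the acyl group from O1 to C4a, and a chiral bifunctional thiourea then closes O1 onto C2 (6-endo oxa-Michael), setting (2S). The step exploits ring A itself: of the two carbons ortho to O1 only C4a is free, because C8 already carries the (Z)-hydroxyprenyl chain, and O1 is the only unsilylated phenol, so acyl shift and ring closure can each go only one way. The precursor is an aryl cinnamate, made from three simple fragments.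

Key step: step 9

Assumption: 2,4-dihydroxy-6-methoxybenzaldehyde, prop-2-yn-1-ol and (E)-caffeic acid are taken as purchased. (TBS = tert-butyldimethylsilyl, Boc = tert-butoxycarbonyl.)

Step 1
Reactants: 1 2,4-dihydroxy-6-methoxybenzaldehyde
Product: 2 4-(tert-butyldimethylsilyloxy)-2-hydroxy-6-methoxybenzaldehyde
Conditions: TBSCl (1.05 equiv), imidazole, CH2Cl2, 0 °C
Reagents that add atoms: TBSCl, CC(C)(C)[Si](C)(C)Cl
Why: Chemoselective silylation, because the 4-OH (para to the formyl group, not hydrogen-bonded) is more acidic and more accessible than the chelated 2-OH, so one equivalent of TBSCl should silylate it alone.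

Step 2
Reactants: 2 4-(tert-butyldimethylsilyloxy)-2-hydroxy-6-methoxybenzaldehyde
Product: 3 tert-butyl [5-(tert-butyldimethylsilyloxy)-2-formyl-3-methoxyphenyl] carbonate
Conditions: Boc2O, i-Pr2NEt, DMAP (cat.), THF, 0 °C → rt
Reagents that add atoms: Boc2O, CC(C)(C)OC(=O)OC(=O)OC(C)(C)C
Why: DMAP-catalysed carbonate formation on the remaining phenol installs the group that later triggers quinone methide formation.

Step 3
Reactants: 3 tert-butyl [5-(tert-butyldimethylsilyloxy)-2-formyl-3-methoxyphenyl] carbonate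
Product: 4 tert-butyl [5-(tert-butyldimethylsilyloxy)-2-(hydroxymethyl)-3-methoxyphenyl] carbonate
Conditions: BH3·THF, THF, 0 °C; pH 7 buffer
Reagents that add atoms: none
Why: Borane reduction of the aldehyde passes through a neutral alkoxyborane and not a free alkoxide, so the aryl carbonate should not migrate before work-up and the silyl ether is inert.

Step 4
Reactants: 5 prop-2-yn-1-ol
Product: 7 (Z)-3-iodo-2-methylprop-2-en-1-ol, via cyclic alkenylmagnesium alkoxide 6 (not isolated)
Conditions: MeMgBr (2.3 equiv), CuI (10 mol %), Et2O/THF, −10 °C → rt; then I2, −78 → 0 °C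
Reagents that add atoms: methylmagnesium bromide, C[Mg]Br; iodine, II
Why: Copper-catalysed anti-carbomagnesiation of the propargylic alkoxide puts methyl on C2 and magnesium on C3 inside a five-membered chelate cis to CH2O, and iodinolysis with retention should give the Z iodide alone, which fixes the side-chain alkene geometry.

Step 5
Reactants: 7 (Z)-3-iodo-2-methylprop-2-en-1-ol
Product: 8 tert-butyl{[(Z)-3-iodo-2-methylprop-2-en-1-yl]oxy}dimethylsilane
Conditions: TBSCl, imidazole, CH2Cl2, 0 °C → rt
Reagents that add atoms: TBSCl, CC(C)(C)[Si](C)(C)Cl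
Why: Standard silylation of a primary allylic alcohol, which leaves the alkene geometry untouched.

Step 6
Reactants: 8 tert-butyl{[(Z)-3-iodo-2-methylprop-2-en-1-yl]oxy}dimethylsilane; 4 tert-butyl [5-(tert-butyldimethylsilyloxy)-2-(hydroxymethyl)-3-methoxyphenyl] carbonate
Product: 12 5-(tert-butyldimethylsilyloxy)-2-[(Z)-4-(tert-butyldimethylsilyloxy)-3-methylbut-2-en-1-yl]-3-methoxyphenol, via alkenyllithium 9 (not isolated), via alkenylmagnesium bromide 10 (not isolated), via ortho-quinone methide 11 (not isolated)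
Conditions: 8 (2.3 equiv), t-BuLi (4.6 equiv), Et2O, −78 °C; MgBr2·OEt2, −78 °C; then 4, −78 °C → rt; aq NH4Cl
Reagents that add atoms: none
Why: Base-triggered ortho-quinone methide generation and 1,4-addition: the first equivalent of the configurationally stable alkenyl Grignard reagent deprotonates 4 so that the Boc group migrates to the benzylic oxygen and leaves as tert-butyl carbonate, and the second equivalent adds to the methide carbon with retention of the Z geometry, freeing exactly the phenol needed next.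

Step 7
Reactants: 13 (E)-3-(3,4-dihydroxyphenyl)prop-2-enoic acid (caffeic acid)
Product: 15 (E)-3-[3,4-bis(tert-butyldimethylsilyloxy)phenyl]prop-2-enoic acid, via tris-silylated caffeate 14 (not isolated)
Conditions: TBSCl (3.3 equiv), imidazole, DMF, rt; then AcOH/THF/H2O, rt
Reagents that add atoms: TBSCl, CC(C)(C)[Si](C)(C)Cl
Why: Exhaustive silylation followed by selective hydrolysis of the far more labile silyl ester should leave both aryl silyl ethers in place.

Step 8
Reactants: 12 5-(tert-butyldimethylsilyloxy)-2-[(Z)-4-(tert-butyldimethylsilyloxy)-3-methylbut-2-en-1-yl]-3-methoxyphenol; 15 (E)-3-[3,4-bis(tert-butyldimethylsilyloxy)phenyl]prop-2-enoic acid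
Product: 16 5-(tert-butyldimethylsilyloxy)-2-[(Z)-4-(tert-butyldimethylsilyloxy)-3-methylbut-2-en-1-yl]-3-methoxyphenyl (E)-3-[3,4-bis(tert-butyldimethylsilyloxy)phenyl]prop-2-enoate
Conditions: EDC·HCl, DMAP, CH2Cl2, 0 °C → rt
Reagents that add atoms: none
Why: Steglich esterification of the only free phenol of 12, under neutral conditions that should spare all silyl ethers and both alkene geometries.

Step 9
Reactants: 16 5-(tert-butyldimethylsilyloxy)-2-[(Z)-4-(tert-butyldimethylsilyloxy)-3-methylbut-2-en-1-yl]-3-methoxyphenyl (E)-3-[3,4-bis(tert-butyldimethylsilyloxy)phenyl]prop-2-enoate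
Product: 18 (2S)-2-[3,4-bis(tert-butyldimethylsilyloxy)phenyl]-5-(tert-butyldimethylsilyloxy)-8-[(Z)-4-(tert-butyldimethylsilyloxy)-3-methylbut-2-en-1-yl]-7-methoxy-2,3-dihydro-4H-chromen-4-one, via 2'-hydroxychalcone 17 (not isolated)
Conditions: hν (310 nm), degassed PhMe (0.01 M), flow, 20 °C; then, in the dark, 1-[3,5-bis(trifluoromethyl)phenyl]-3-(6′-methoxycinchonan-9-yl)thiourea (10 mol %; 9-epi-quinine or 9-epi-quinidine series, the pseudoenantiomer that gives (2S)-18 being chosen by trial), −20 °C
Reagents that add atoms: none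
Why: Excitation of the cinnamoyl ester should cleave the aryl O–acyl bond homolytically, and recombination of the caged aryloxy/acyl radical pair at the ortho carbon followed by tautomerisation (photo-Fries rearrangement, known for aryl cinnamates) forms the C4–C4a bond and gives 2'-hydroxychalcone 17. In the dark the quinuclidine nitrogen of the catalyst deprotonates the freed phenol while the thiourea binds the enone carbonyl, and the phenoxide adds to the β-carbon to form the O1–C2 bond; the closest known reaction types are the tandem photo-Fries/oxa-Michael route to chroman-4-ones and the cinchona-thiourea-catalysed cyclisation of 2'-hydroxychalcones to flavanones. Ring C closes in the 6-endo-trig mode (intramolecular oxa-Michael addition), helped by the twist that the two ortho substituents impose on the aryl ketone. The new stereocenter C2 is controlled by the chiral catalyst, which should shield one face of the enone and deliver the (2S) product. The step needs ortho-selective acyl migration and a single site of ring closure: C8 is blocked by the side chain so that only C4a can accept the acyl group ortho to O1, and the silyl ether on the other flanking oxygen leaves O1 as the only nucleophile, which rules out the 6-substituted isomer. Low temperature and a short contact time are meant to keep reversible retro-oxa-Michael opening from eroding the kinetic enantioselectivity.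

Step 10
Reactants: 18 (2S)-2-[3,4-bis(tert-butyldimethylsilyloxy)phenyl]-5-(tert-butyldimethylsilyloxy)-8-[(Z)-4-(tert-butyldimethylsilyloxy)-3-methylbut-2-en-1-yl]-7-methoxy-2,3-dihydro-4H-chromen-4-one
Product: 19 (2S)-2-(3,4-dihydroxyphenyl)-5-hydroxy-8-[(Z)-4-hydroxy-3-methylbut-2-en-1-yl]-7-methoxy-2,3-dihydro-4H-chromen-4-one
Conditions: HF·pyridine, pyridine, THF, 0 °C → rt
Reagents that add atoms: none
Why: Global desilylation with buffered HF·pyridine cleaves all four Si–O bonds without a base, so retro-oxa-Michael ring opening at C2 should not occur and the Z-allylic alcohol should be released unchanged.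

Compound list
1 | 2,4-dihydroxy-6-methoxybenzaldehyde | COc1cc(O)cc(O)c1C=O | starting material
2 | 4-(tert-butyldimethylsilyloxy)-2-hydroxy-6-methoxybenzaldehyde | COc1cc(O[Si](C)(C)C(C)(C)C)cc(O)c1C=O | intermediate
3 | tert-butyl [5-(tert-butyldimethylsilyloxy)-2-formyl-3-methoxyphenyl] carbonate | COc1cc(O[Si](C)(C)C(C)(C)C)cc(OC(=O)OC(C)(C)C)c1C=O | intermediate
4 | tert-butyl [5-(tert-butyldimethylsilyloxy)-2-(hydroxymethyl)-3-methoxyphenyl] carbonate | COc1cc(O[Si](C)(C)C(C)(C)C)cc(OC(=O)OC(C)(C)C)c1CO | intermediate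
5 | prop-2-yn-1-ol | C#CCO | starting material
6 | 4-methyl-2,5-dihydro-1,2-oxamagnesole (cyclic (Z)-alkenylmagnesium alkoxide) | CC1=C[Mg]OC1 | intermediate
7 | (Z)-3-iodo-2-methylprop-2-en-1-ol | I/C=C(/C)CO | intermediate
8 | tert-butyl{[(Z)-3-iodo-2-methylprop-2-en-1-yl]oxy}dimethylsilane | I/C=C(/C)CO[Si](C)(C)C(C)(C)C | intermediate
9 | [(Z)-3-(tert-butyldimethylsilyloxy)-2-methylprop-1-en-1-yl]lithium | [Li]/C=C(/C)CO[Si](C)(C)C(C)(C)C | intermediate
10 | [(Z)-3-(tert-butyldimethylsilyloxy)-2-methylprop-1-en-1-yl]magnesium bromide | Br[Mg]/C=C(/C)CO[Si](C)(C)C(C)(C)C | intermediate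
11 | 3-(tert-butyldimethylsilyloxy)-5-methoxy-6-methylidenecyclohexa-2,4-dien-1-one | C=C1C(=O)C=C(O[Si](C)(C)C(C)(C)C)C=C1OC | intermediate
12 | 5-(tert-butyldimethylsilyloxy)-2-[(Z)-4-(tert-butyldimethylsilyloxy)-3-methylbut-2-en-1-yl]-3-methoxyphenol | COc1cc(O[Si](C)(C)C(C)(C)C)cc(O)c1C/C=C(/C)CO[Si](C)(C)C(C)(C)C | intermediate
13 | (E)-3-(3,4-dihydroxyphenyl)prop-2-enoic acid (caffeic acid) | OC(=O)/C=C/c1ccc(O)c(O)c1 | starting material
14 | tert-butyldimethylsilyl (E)-3-[3,4-bis(tert-butyldimethylsilyloxy)phenyl]prop-2-enoate | CC(C)(C)[Si](C)(C)OC(=O)/C=C/c1ccc(O[Si](C)(C)C(C)(C)C)c(O[Si](C)(C)C(C)(C)C)c1 | intermediate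
15 | (E)-3-[3,4-bis(tert-butyldimethylsilyloxy)phenyl]prop-2-enoic acid | OC(=O)/C=C/c1ccc(O[Si](C)(C)C(C)(C)C)c(O[Si](C)(C)C(C)(C)C)c1 | intermediate
16 | 5-(tert-butyldimethylsilyloxy)-2-[(Z)-4-(tert-butyldimethylsilyloxy)-3-methylbut-2-en-1-yl]-3-methoxyphenyl (E)-3-[3,4-bis(tert-butyldimethylsilyloxy)phenyl]prop-2-enoate | COc1cc(O[Si](C)(C)C(C)(C)C)cc(OC(=O)/C=C/c2ccc(O[Si](C)(C)C(C)(C)C)c(O[Si](C)(C)C(C)(C)C)c2)c1C/C=C(/C)CO[Si](C)(C)C(C)(C)C | intermediate
17 | (E)-3-[3,4-bis(tert-butyldimethylsilyloxy)phenyl]-1-{6-(tert-butyldimethylsilyloxy)-3-[(Z)-4-(tert-butyldimethylsilyloxy)-3-methylbut-2-en-1-yl]-2-hydroxy-4-methoxyphenyl}prop-2-en-1-one | COc1cc(O[Si](C)(C)C(C)(C)C)c(C(=O)/C=C/c2ccc(O[Si](C)(C)C(C)(C)C)c(O[Si](C)(C)C(C)(C)C)c2)c(O)c1C/C=C(/C)CO[Si](C)(C)C(C)(C)C | intermediate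
18 | (2S)-2-[3,4-bis(tert-butyldimethylsilyloxy)phenyl]-5-(tert-butyldimethylsilyloxy)-8-[(Z)-4-(tert-butyldimethylsilyloxy)-3-methylbut-2-en-1-yl]-7-methoxy-2,3-dihydro-4H-chromen-4-one | COc1cc(O[Si](C)(C)C(C)(C)C)c2c(c1C/C=C(/C)CO[Si](C)(C)C(C)(C)C)O[C@H](c1ccc(O[Si](C)(C)C(C)(C)C)c(O[Si](C)(C)C(C)(C)C)c1)CC2=O | intermediate
19 | (2S)-2-(3,4-dihydroxyphenyl)-5-hydroxy-8-[(Z)-4-hydroxy-3-methylbut-2-en-1-yl]-7-methoxy-2,3-dihydro-4H-chromen-4-one | COc1cc(O)c2c(c1C/C=C(/C)CO)O[C@H](c1ccc(O)c(O)c1)CC2=O | target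

Total step count: 10. Longest linear sequence: 7 steps (steps 1, 2, 3, 6, 8, 9, 10).

Steps most likely to fail

Step 9. The excited cinnamoyl ester may relax mainly by E/Z isomerisation of its double bond, or migrate to the para carbon or fragment, instead of shifting to C4a. The facial discrimination in the ring closure may also be modest, or be eroded by reversible ring opening. The fallback uses a different C–C bond-forming logic and a different source of enantiopurity, sets out from phenol 12 and acid 15, and comes back at 18. Acid 15 is converted with oxalyl chloride and catalytic DMF into (E)-3-[3,4-bis(tert-butyldimethylsilyloxy)phenyl]prop-2-enoyl chloride F1. The bromomagnesium phenoxide of 12 (EtMgBr, toluene) should be acylated by F1 at its only free ortho carbon under magnesium-template control, giving chalcone 17, here isolated. DBU in CH2Cl2 should close it to the racemic tetra-silylated flavanone F2. Kinetic resolution by asymmetric transfer hydrogenation ([Cp*RhCl((R,R)-TsDPEN)], HCO2H/Et3N, EtOAc, stopped near half conversion) should reduce the (2R)-ketone to the (2R,4R)-cis-flavan-4-ol F3 and leave the (2S)-ketone, which after chromatographic separation is 18.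

Step 6. Silicon may migrate from oxygen to carbon in the alkenyllithium, the alkenyl Grignard reagent may be protonated prematurely, or the electron-rich quinone methide may self-condense faster than it is trapped. The fallback replaces the conjugate addition by a cross-coupling, sets out from 4 and 8, and comes back at 12. Alcohol 4 is converted (MsCl, Et3N, LiCl, THF, 0 °C) into tert-butyl [5-(tert-butyldimethylsilyloxy)-2-(chloromethyl)-3-methoxyphenyl] carbonate F4. Zinc insertion (Zn dust, LiCl, THF) should give the benzylic zinc chloride F5. Negishi coupling of F5 with iodide 8 (Pd(PPh3)4, THF, rt) should proceed with retention of the Z geometry to tert-butyl {5-(tert-butyldimethylsilyloxy)-2-[(Z)-4-(tert-butyldimethylsilyloxy)-3-methylbut-2-en-1-yl]-3-methoxyphenyl} carbonate F6. Piperidine in CH2Cl2 should cleave the aryl carbonate without touching the silyl ethers, giving 12.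

Step 10. The hindered aryl silyl ethers may cleave slowly, prolonged exposure to HF may ionise the allylic alcohol, and a more basic fluoride source would risk ring opening at C2 with loss of configuration. The fallback replaces the single global cleavage by an orthogonal two-stage unmasking, sets out from 18, and comes back at 19. KHF2 in MeOH at rt should cleave only the three aryl silyl ethers, giving (2S)-8-[(Z)-4-(tert-butyldimethylsilyloxy)-3-methylbut-2-en-1-yl]-2-(3,4-dihydroxyphenyl)-5-hydroxy-7-methoxy-2,3-dihydro-4H-chromen-4-one F7. PPTS in MeOH at rt should then remove the primary silyl ether by acid-catalysed methanolysis, giving 19.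

Further compounds
F1 | step 9 | (E)-3-[3,4-bis(tert-butyldimethylsilyloxy)phenyl]prop-2-enoyl chloride | ClC(=O)/C=C/c1ccc(O[Si](C)(C)C(C)(C)C)c(O[Si](C)(C)C(C)(C)C)c1
F2 | step 9 | racemic 2-[3,4-bis(tert-butyldimethylsilyloxy)phenyl]-5-(tert-butyldimethylsilyloxy)-8-[(Z)-4-(tert-butyldimethylsilyloxy)-3-methylbut-2-en-1-yl]-7-methoxy-2,3-dihydro-4H-chromen-4-one | COc1cc(O[Si](C)(C)C(C)(C)C)c2c(c1C/C=C(/C)CO[Si](C)(C)C(C)(C)C)OC(c1ccc(O[Si](C)(C)C(C)(C)C)c(O[Si](C)(C)C(C)(C)C)c1)CC2=O
F3 | step 9 | (2R,4R)-2-[3,4-bis(tert-butyldimethylsilyloxy)phenyl]-5-(tert-butyldimethylsilyloxy)-8-[(Z)-4-(tert-butyldimethylsilyloxy)-3-methylbut-2-en-1-yl]-7-methoxy-3,4-dihydro-2H-chromen-4-ol | COc1cc(O[Si](C)(C)C(C)(C)C)c2c(c1C/C=C(/C)CO[Si](C)(C)C(C)(C)C)O[C@@H](c1ccc(O[Si](C)(C)C(C)(C)C)c(O[Si](C)(C)C(C)(C)C)c1)C[C@H]2O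
F4 | step 6 | tert-butyl [5-(tert-butyldimethylsilyloxy)-2-(chloromethyl)-3-methoxyphenyl] carbonate | COc1cc(O[Si](C)(C)C(C)(C)C)cc(OC(=O)OC(C)(C)C)c1CCl
F5 | step 6 | {2-[(tert-butoxycarbonyl)oxy]-4-(tert-butyldimethylsilyloxy)-6-methoxybenzyl}zinc chloride | COc1cc(O[Si](C)(C)C(C)(C)C)cc(OC(=O)OC(C)(C)C)c1C[Zn]Cl
F6 | step 6 | tert-butyl {5-(tert-butyldimethylsilyloxy)-2-[(Z)-4-(tert-butyldimethylsilyloxy)-3-methylbut-2-en-1-yl]-3-methoxyphenyl} carbonate | COc1cc(O[Si](C)(C)C(C)(C)C)cc(OC(=O)OC(C)(C)C)c1C/C=C(/C)CO[Si](C)(C)C(C)(C)C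
F7 | step 10 | (2S)-8-[(Z)-4-(tert-butyldimethylsilyloxy)-3-methylbut-2-en-1-yl]-2-(3,4-dihydroxyphenyl)-5-hydroxy-7-methoxy-2,3-dihydro-4H-chromen-4-one | COc1cc(O)c2c(c1C/C=C(/C)CO[Si](C)(C)C(C)(C)C)O[C@H](c1ccc(O)c(O)c1)CC2=O
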